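**Plan**

- Retrosynthesis: the lactone O1–C5 bond is cut first, which turns C5–O/C6–OH into a terminal (R)-oxirane and the lactone carbonyl into a tert-butyl ester. The acyclic 2-acyl-3-oxo ester is then cut at C3–C(acyl) (C-acylation) and at C3–C4 (Claisen), and the iso-C15 chain between C11 and C12 of the acid.
- Forward: copper-catalysed coupling gives the iso-fatty acid; methyl (R)-glycidate is condensed with the enolate of tert-butyl acetate; the epoxy β-keto ester is C-acylated with the fatty acyl chloride; the furanone ring, the only ring of the target, is closed last.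
- Enabling feature: C5 is both the α-carbon of the C4 carbonyl and, with exocyclic C6, a vicinal dioxygenated pair, so C5/C6 can be carried as an oxirane ring that the ester oxygen opens at C5.
- The side-chain C=O and C4=O sit 1,3 across C3 and can be tied into a six-membered O–B–O chelate ring; neither this ring nor the oxirane is in the target, and methanol removes the boron.
- Stereochemistry: the single stereocentre C5 comes from commercial methyl (R)-glycidate and is inverted once, in the ring closure, to (S).

Key step: step 4

Remark: 2-acyl-3-oxo esters and 3-acyltetronic acids exist as chelated enols and are drawn in one tautomeric form; ring atoms are numbered O1, C2 (lactone C=O), C3 (acylated), C4 (C–OH), C5 (stereocentre), C6 (CH2OH).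

**Step 1**
Reactants: 1 11-bromoundecanoic acid; 2 isobutylmagnesium bromide
Product: 3 13-methyltetradecanoic acid
Conditions: 2 (3 equiv), Li2CuCl4 (3 mol %), THF, −20 °C → rt; then aq. HCl
Reagents that add atoms: none
Why: Kochi-type Li2CuCl4-catalysed coupling of a primary alkyl Grignard reagent with a primary alkyl bromide should tolerate the bromomagnesium carboxylate formed by the first equivalent of 2; no stereocentre is involved.

**Step 2**
Reactants: 4 methyl (2R)-oxirane-2-carboxylate (methyl (R)-glycidate); 5 tert-butyl acetate
Product: 6 tert-butyl 3-[(2R)-oxiran-2-yl]-3-oxopropanoate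
Conditions: 5 (2.3 equiv), LiN(SiMe3)2 (2.2 equiv), THF, −78 °C; then 4, −78 °C; AcOH quench at −78 °C
Reagents that add atoms: none
Why: Crossed Claisen condensation, in which the ester enolate should add to the activated α-alkoxy ester carbonyl at −78 °C much faster than it opens the oxirane, the product is held as its enolate against a second addition, and the non-enolisable oxirane stereocentre of 4 is carried over unchanged.

**Step 3**
Reactants: 3 13-methyltetradecanoic acid; 6 tert-butyl 3-[(2R)-oxiran-2-yl]-3-oxopropanoate
Product: 8 tert-butyl 15-methyl-2-[(2R)-oxirane-2-carbonyl]-3-oxohexadecanoate, via 13-methyltetradecanoyl chloride 7 (not isolated)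
Conditions: 3, (COCl)2 (1.2 equiv), DMF (cat.), CH2Cl2, 0 °C → rt, concentrate; then 6, MgCl2 (1 equiv), pyridine (2 equiv), CH2Cl2, 0 °C → rt; cold aq. citric acid
Reagents that add atoms: none
Why: Soft-enolisation C-acylation of a β-keto ester through its divalent magnesium chelate with an acid chloride, in which the more acidic 2-acyl product stays chelated (favouring C- over O-acylation and preventing a second acylation) and the oxirane centre is not touched.

**Step 4**
Reactants: 8 tert-butyl 15-methyl-2-[(2R)-oxirane-2-carbonyl]-3-oxohexadecanoate
Product: 11 (5S)-4-hydroxy-5-(hydroxymethyl)-3-(13-methyltetradecanoyl)furan-2(5H)-one, via difluoroboron chelate of the epoxy triketo ester 9 (not isolated), via difluoroboron chelate of the tetronic acid 10 (not isolated)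
Conditions: BF3·OEt2 (3 equiv), CH2Cl2, −40 °C → rt; then MeOH, 60 °C
Reagents that add atoms: none
Why: Proposed new method: BF3 should first tie the side-chain C=O and C4=O oxygens of the enolised 2-acyl-3-oxo ester into a six-membered difluoroboron chelate (9), which keeps C3 sp2 (no decarboxylation should the ester cleave early), removes the side-chain oxygen as a nucleophile (no 3(2H)-furanone) and holds the ester carbon next to the oxirane carbon C5. A second BF3 then activates the oxirane, the ester carbonyl oxygen opens it at C5 from the rear (SN2) in a 5-exo-tet closure that forms O1–C5, the 2-tert-butoxyoxolenium ion loses 2-methylpropene, and the oxirane oxygen stays on C6 as the free CH2OH; methanol finally cleaves the B–O bonds of 10. The closest known reaction types are the thermal cyclisation of 2-acyl-4-halo-3-oxo esters to 3-acyltetronic acids by the ester oxygen, the Lewis-acid opening of oxiranes by tert-butyl esters and carbonates with loss of 2-methylpropene, and the methanolysis of BF2 chelates of 3-acyl tetronic and tetramic acids. The C5 stereocentre is controlled by the (R)-oxirane carbon of 8, which is inverted to (S); a cation at C5, alpha to the chelated carbonyl, is not accessible, so no SN1 leakage is expected. The step needs closure at C5 and not at the terminal C6 (6-endo), and by the ester and not the ketone oxygen: the first is entrusted to the exo geometry (C5 is the nearer carbon to the ortho-like ester and can be reached more nearly in line with the breaking C–O bond), the second to the chelate.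

**Compound list**

1 | 11-bromoundecanoic acid | OC(=O)CCCCCCCCCCBr | starting material
2 | isobutylmagnesium bromide, (CH3)2CHCH2MgBr | CC(C)C[Mg]Br | starting material
3 | 13-methyltetradecanoic acid | CC(C)CCCCCCCCCCCC(=O)O | intermediate
4 | methyl (2R)-oxirane-2-carboxylate | COC(=O)[C@H]1CO1 | starting material
5 | tert-butyl acetate | CC(=O)OC(C)(C)C | starting material
6 | tert-butyl 3-[(2R)-oxiran-2-yl]-3-oxopropanoate | CC(C)(C)OC(=O)CC(=O)[C@H]1CO1 | intermediate
7 | 13-methyltetradecanoyl chloride | CC(C)CCCCCCCCCCCC(=O)Cl | intermediate (not isolated)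
8 | tert-butyl 15-methyl-2-[(2R)-oxirane-2-carbonyl]-3-oxohexadecanoate (triketo form drawn; chelated enol) | CC(C)CCCCCCCCCCCC(=O)C(C(=O)OC(C)(C)C)C(=O)[C@H]1CO1 | intermediate
9 | difluoroboron chelate of 8 (BF2 on the side-chain C=O and C4–O oxygens; tert-butyl ester and (R)-oxirane intact) | CC(C)CCCCCCCCCCCC1=[O+][B-](F)(F)OC(=C1C(=O)OC(C)(C)C)[C@H]1CO1 | intermediate (not isolated)
10 | difluoroboron chelate of 11 (BF2 on the side-chain C=O and C4–O oxygens; (5S), free CH2OH) | CC(C)CCCCCCCCCCCC1=[O+][B-](F)(F)OC2=C1C(=O)O[C@H]2CO | intermediate (not isolated)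
11 | (5S)-4-hydroxy-5-(hydroxymethyl)-3-(13-methyltetradecanoyl)furan-2(5H)-one | CC(C)CCCCCCCCCCCC(=O)C1=C(O)[C@H](CO)OC1=O | target

**Count**

Total steps: 4. Longest linear sequence: 3 steps (1 → 3 → 4, or 2 → 3 → 4).

**Steps most likely to fail**

1. Step 4 (proposed method). What may go wrong: attack of the ester oxygen on the terminal oxirane carbon instead of C5 (6-endo closure, whose later acyl shift would also erode the configuration), opening of the activated oxirane by fluoride, or loss of the tert-butyl group before the ring has closed. The fallback uses known chemistry, sets out from 3 and returns at 11; the C5–O bond is taken from the chiral pool and the ring is closed at C3–C4. Acid 3 is condensed with Meldrum's acid (DCC, DMAP, CH2Cl2) to 5-(1-hydroxy-13-methyltetradecylidene)-2,2-dimethyl-1,3-dioxane-4,6-dione F1. Commercial methyl (S)-2,2-dimethyl-1,3-dioxolane-4-carboxylate is hydrolysed at the acetal (aq. AcOH, 40 °C) to methyl (2S)-2,3-dihydroxypropanoate F2, which is tritylated at the primary hydroxyl (TrCl, pyridine) to methyl (2S)-2-hydroxy-3-(trityloxy)propanoate F3. Heating F1 with F3 in toluene should give, through the acylketene, methyl (2S)-2-[(15-methyl-3-oxohexadecanoyl)oxy]-3-(trityloxy)propanoate F4. Dieckmann cyclisation (Bu4NF, THF, rt) should then give (5S)-4-hydroxy-3-(13-methyltetradecanoyl)-5-[(trityloxy)methyl]furan-2(5H)-one F5, and HCl in MeOH removes the trityl group to give 11 with the glycerate configuration retained at C5.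

2. Step 3. What may go wrong: opening of the magnesium-activated oxirane by chloride, O- instead of C-acylation, or early closure of an enolate oxygen onto the oxirane. The fallback sets out from 6 and 7 and returns at 8, without any Lewis acid. Compound 6 is O-acylated on purpose with 7 (Et3N, CH2Cl2, 0 °C) to the enol ester tert-butyl 3-[(13-methyltetradecanoyl)oxy]-3-[(2R)-oxiran-2-yl]prop-2-enoate F6 (E/Z mixture, both usable). The acyl group is then moved from oxygen to C2 by nucleophilic acyl-transfer catalysis (DMAP cat., Et3N, toluene, rt), driven by formation of the chelated enol of 8.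

3. Step 2. What may go wrong: attack of the lithium enolate on the oxirane, a second addition to the new ketone on warming, or base-induced oligomerisation of the glycidate. The fallback sets out from 7 (made from 3 as in step 3), 5 and 4, bypasses 6 and returns at 8 by reversing the roles of the two acyl partners. The lithium enolate of 5 (2 equiv, LiN(SiMe3)2, THF, −78 °C) is acylated with 7 to tert-butyl 15-methyl-3-oxohexadecanoate F7. Ester 4 is saponified (KOH, EtOH, 0 °C) to potassium (2R)-oxirane-2-carboxylate F8 and converted ((COCl)2, DMF cat., Et2O, 0 °C) to (2R)-oxirane-2-carbonyl chloride F9. F9 is used at once to C-acylate the divalent magnesium chelate of F7 (MgCl2, pyridine, CH2Cl2, 0 °C), giving 8.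

**Further compounds**

F1 | step 4 | 5-(1-hydroxy-13-methyltetradecylidene)-2,2-dimethyl-1,3-dioxane-4,6-dione | CC(C)CCCCCCCCCCCC(O)=C1C(=O)OC(C)(C)OC1=O
F2 | step 4 | methyl (2S)-2,3-dihydroxypropanoate | COC(=O)[C@@H](O)CO
F3 | step 4 | methyl (2S)-2-hydroxy-3-(trityloxy)propanoate | COC(=O)[C@@H](O)COC(c1ccccc1)(c1ccccc1)c1ccccc1
F4 | step 4 | methyl (2S)-2-[(15-methyl-3-oxohexadecanoyl)oxy]-3-(trityloxy)propanoate | CC(C)CCCCCCCCCCCC(=O)CC(=O)O[C@@H](COC(c1ccccc1)(c1ccccc1)c1ccccc1)C(=O)OC
F5 | step 4 | (5S)-4-hydroxy-3-(13-methyltetradecanoyl)-5-[(trityloxy)methyl]furan-2(5H)-one | CC(C)CCCCCCCCCCCC(=O)C1=C(O)[C@H](COC(c2ccccc2)(c2ccccc2)c2ccccc2)OC1=O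
F6 | step 3 | tert-butyl 3-[(13-methyltetradecanoyl)oxy]-3-[(2R)-oxiran-2-yl]prop-2-enoate (E/Z not defined) | CC(C)CCCCCCCCCCCC(=O)OC(=CC(=O)OC(C)(C)C)[C@H]1CO1
F7 | step 2 | tert-butyl 15-methyl-3-oxohexadecanoate | CC(C)CCCCCCCCCCCC(=O)CC(=O)OC(C)(C)C
F8 | step 2 | potassium (2R)-oxirane-2-carboxylate | [K+].[O-]C(=O)[C@H]1CO1
F9 | step 2 | (2R)-oxirane-2-carbonyl chloride | ClC(=O)[C@H]1CO1
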